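Whatever else happens in this flask, first end groups, links and isomer of the product always add up to the charge, so each first end group lost has passed once through the coupling with second end groups.

    first end groups + second end groups → links + by-product (k1 = 6.97 × 10⁻⁴ M⁻¹ min⁻¹)
    solid second end groups ⇌ second end groups, rate k2*(cs2 - [second end groups]) while solid is left; crystals form when [second end groups] > cs2 (cs2 = 0.17 M, k2 = 8.58 × 10⁻⁴ min⁻¹)
    links ⇌ isomer of the product (K3 = 0.33, k3 = 5.23 × 10⁻⁵ min⁻¹)

first end groups 2.5 M; solid second end groups 2.50 M; time 50 h

- given per volume of solution although it is solid: solid second end groups
- at the start none of the solid second end groups is in solution
- run time (flask): 50 h

- the links standing at 50 h, as a percentage of the first end groups charged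
- concentration of second end groups in solution at 50 h, in percent of saturation

**What does the coupling rate hang on?** On [first end groups] times [second end groups], and the second of these has to come out of the solid. Setting the dissolution coefficient times the gap to saturation equal to the coupling constant times [first end groups] times [second end groups] gives 0.0561 M at the charge. This is the balance level: the solubility times the dissolution coefficient, divided by the dissolution coefficient plus the coupling constant times [first end groups].

**Does the flask reach it in time?** Yes, its approach time, one over the denominator of that level, is 6.41 h, shorter than the run of 50 h.

**Can the solid give out?** Not by 50 h in this flask, since up to then dissolution can deliver at most 0.438 M, less than the 2.50 M charged.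

**So what replaces the curve?** Its mean: a flat level that starts one approach time late. First end groups then decay pseudo-first-order, and 9.72% of them are used.

**But the level is not flat, is it?** No. With fewer first end groups it rises to 0.0600 M, and the mean of the two ends raises the share used to 10.0%. The flat curve was therefore 0.28 percentage points low.

**And the links?** Their forward half-life of 9.2 d is longer than the run. With a mean link amount of 0.5 of the final one, and the way back not counted, they lose 6.84% of what was formed to the isomer. I commit to 9.35% links and 35.3% of saturation.

The forecast, slightly higher on links, gives 9.5% and 35.1%, holding that “the dissolved second end groups settle within about 400 min at a quasi-steady level”.

The flask gives 9.38% and 35.0%.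

This flask is not at rest at 50 h: 90.0% of the first end groups and 87.7% of the solid, each of its own charge, still stand. As [first end groups] falls, the balance level rises. With the [first end groups] standing in the same flask read at 8.0 d, it gives 0.0763 M against a [second end groups] of 0.0751 M, and links reach 33.3%. At ten times the time it gives 0.126 M against a [second end groups] of 0.124 M. By then first end groups are down to 17.0%, solid to 12.1% of its charge, links stand at 64.6% and isomer of the product at 18.3%.

The constants used here were chosen freely; the flask was simulated.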